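**Retrosynthetic overview** (lines run from the building blocks to the target; read upward for the disconnections)
1. Aryl–allyl bond: 2,3-dibromopropene 1 + guaiacyl pinacolboronate 2 → 2-bromoallylarene 3 (allyl–aryl Suzuki).
2. Styrenyl C=C: 4-vinylguaiacol 4 + isopropenyl-Bpin 5 → (Z)-alkenylboronate 6 (cross-metathesis).
3. Diene C–C bond: 3 + 6 → unprotected lignan-type diene 7, which already carries the aryl, methyl and benzyl groups of the benzenoid ring.
4. Key disconnection C4a–C5 / C8–C8a: 7 + 2-methoxy-1,4-benzoquinone 8 → [4+2] adduct 9 → 10 → 11 → 12 → larreantin 13 in one flask, with excess 8 as hydrogen acceptor. This copies the presumed biogenesis (lignan diene + methoxyquinone, then dehydrogenation).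
5. Ring order: the quinone ring is bought in 8; the benzenoid ring is the only ring formed, last, and is aromatised at once.

Assumption: larreantin has no stereocentre and no configurationally stable axis (the 8-aryl ring has no ortho substituent), so "single enantiomer" means the achiral compound as drawn.

**Step 1**
Reactants: 1 2,3-dibromoprop-1-ene; 2 2-methoxy-4-(4,4,5,5-tetramethyl-1,3,2-dioxaborolan-2-yl)phenol
Product: 3 4-(2-bromoprop-2-en-1-yl)-2-methoxyphenol
Conditions: 1 (1.5 equiv), Pd(PPh3)4 (3 mol%), K2CO3 (2.5 equiv), THF/H2O 5:1, 40 °C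
Reagents that add atoms: none
Why: Suzuki–Miyaura allyl–aryl coupling, in which Pd(0) ionises the allylic C–Br bond of 1 much faster than it inserts into the vinylic C–Br bond, so the symmetrical 2-bromo-π-allyl complex is arylated once and the vinyl bromide is kept for step 3; no stereocentre is formed.

**Step 2**
Reactants: 4 4-ethenyl-2-methoxyphenol; 5 4,4,5,5-tetramethyl-2-(prop-1-en-2-yl)-1,3,2-dioxaborolane
Product: 6 2-methoxy-4-[(1Z)-2-(4,4,5,5-tetramethyl-1,3,2-dioxaborolan-2-yl)prop-1-en-1-yl]phenol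
Conditions: Hoveyda–Grubbs II (5 mol%), 5 (3 equiv), CH2Cl2, 40 °C, Ar sweep
Reagents that add atoms: none
Why: Ruthenium-catalysed olefin cross-metathesis of a styrene with a 1,1-disubstituted alkenylboronate that does not homodimerise, driven by loss of ethene; the bulky Bpin group ends up trans to the aryl group, which gives the (Z)-alkene (aryl cis to methyl) needed for the (E)-diene.

**Step 3**
Reactants: 3 4-(2-bromoprop-2-en-1-yl)-2-methoxyphenol; 6 2-methoxy-4-[(1Z)-2-(4,4,5,5-tetramethyl-1,3,2-dioxaborolan-2-yl)prop-1-en-1-yl]phenol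
Product: 7 4-[(1E)-3-(4-hydroxy-3-methoxybenzyl)-2-methylbuta-1,3-dien-1-yl]-2-methoxyphenol
Conditions: Pd(dppf)Cl2 (5 mol%), K2CO3 (4 equiv), 1,4-dioxane/H2O 4:1, 70 °C, degassed; product used promptly
Reagents that add atoms: none
Why: Suzuki–Miyaura alkenyl–alkenyl coupling, which tolerates free phenols and proceeds with retention of alkene geometry, so the aryl group stays trans to the new diene carbon and the (E)-1-aryl diene can reach the s-cis conformation.

**Step 4**
Reactants: 7 4-[(1E)-3-(4-hydroxy-3-methoxybenzyl)-2-methylbuta-1,3-dien-1-yl]-2-methoxyphenol; 8 2-methoxycyclohexa-2,5-diene-1,4-dione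
Product: 13 larreantin, via cycloadduct 9 (not isolated), via dihydronaphthalenediol 10 (not isolated), via dihydronaphthoquinone 11 (not isolated), via naphthalenediol 12 (not isolated)
Conditions: 8 (3.5 equiv), PhMe, 80 °C; then AcOH (20 vol%), 80 °C, same flask
Reagents that add atoms: none
Why: Diels–Alder reaction followed by acid-catalysed enolisation and two quinone transfer dehydrogenations, in which the CH2 terminus of the 1-aryl diene (largest HOMO coefficient) bonds to C5 of 8 (β to the C1 carbonyl, the more electron-poor one because C4=O is a vinylogous ester), so the aryl group ends up peri to C1=O next to C2–OMe; 8 is a stronger oxidant than the methoxynaphthoquinone, and aromatisation destroys the three transient (endo, racemic) stereocentres of 9.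

**Compound list**
1 | 2,3-dibromoprop-1-ene | C=C(Br)CBr | starting material
2 | 2-methoxy-4-(4,4,5,5-tetramethyl-1,3,2-dioxaborolan-2-yl)phenol | COc1cc(B2OC(C)(C)C(C)(C)O2)ccc1O | starting material
3 | 4-(2-bromoprop-2-en-1-yl)-2-methoxyphenol | COc1cc(CC(Br)=C)ccc1O | intermediate
4 | 4-ethenyl-2-methoxyphenol (4-vinylguaiacol) | COc1cc(C=C)ccc1O | starting material
5 | 4,4,5,5-tetramethyl-2-(prop-1-en-2-yl)-1,3,2-dioxaborolane | CC(=C)B1OC(C)(C)C(C)(C)O1 | starting material
6 | 2-methoxy-4-[(1Z)-2-(4,4,5,5-tetramethyl-1,3,2-dioxaborolan-2-yl)prop-1-en-1-yl]phenol | COc1cc(/C=C(\C)B2OC(C)(C)C(C)(C)O2)ccc1O | intermediate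
7 | 4-[(1E)-3-(4-hydroxy-3-methoxybenzyl)-2-methylbuta-1,3-dien-1-yl]-2-methoxyphenol | COc1cc(/C=C(\C)C(=C)Cc2ccc(O)c(OC)c2)ccc1O | intermediate
8 | 2-methoxycyclohexa-2,5-diene-1,4-dione (2-methoxy-1,4-benzoquinone) | COC1=CC(=O)C=CC1=O | starting material
9 | racemic endo cycloadduct, H-4a, H-8 and H-8a all cis (one enantiomer drawn): 6-(4-hydroxy-3-methoxybenzyl)-8-(4-hydroxy-3-methoxyphenyl)-2-methoxy-7-methyl-4a,5,8,8a-tetrahydronaphthalene-1,4-dione | COC1=CC(=O)[C@@H]2CC(Cc3ccc(O)c(OC)c3)=C(C)[C@H](c3ccc(O)c(OC)c3)[C@@H]2C1=O | intermediate (not isolated)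
10 | racemic 6-(4-hydroxy-3-methoxybenzyl)-8-(4-hydroxy-3-methoxyphenyl)-2-methoxy-7-methyl-5,8-dihydronaphthalene-1,4-diol | COc1cc(O)c2CC(Cc3ccc(O)c(OC)c3)=C(C)C(c3ccc(O)c(OC)c3)c2c1O | intermediate (not isolated)
11 | racemic 6-(4-hydroxy-3-methoxybenzyl)-8-(4-hydroxy-3-methoxyphenyl)-2-methoxy-7-methyl-5,8-dihydronaphthalene-1,4-dione | COC1=CC(=O)C2=C(C1=O)C(c3ccc(O)c(OC)c3)C(C)=C(Cc3ccc(O)c(OC)c3)C2 | intermediate (not isolated)
12 | 6-(4-hydroxy-3-methoxybenzyl)-8-(4-hydroxy-3-methoxyphenyl)-2-methoxy-7-methylnaphthalene-1,4-diol | COc1cc(O)c2cc(Cc3ccc(O)c(OC)c3)c(C)c(-c3ccc(O)c(OC)c3)c2c1O | intermediate (not isolated)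
13 | larreantin, 6-(4-hydroxy-3-methoxybenzyl)-8-(4-hydroxy-3-methoxyphenyl)-2-methoxy-7-methylnaphthalene-1,4-dione (achiral) | COC1=CC(=O)c2cc(Cc3ccc(O)c(OC)c3)c(C)c(-c3ccc(O)c(OC)c3)c2C1=O | target

**Totals**
Total steps: 4. Longest linear sequence: 3 (step 1 or step 2, then steps 3 and 4).

**Steps most likely to fail**

Step 4 (most likely). The risks are an imperfect regioisomer ratio in the uncatalysed cycloaddition, side reactions of the electron-rich hydroxystyrene diene with the quinone, and incomplete aromatisation. The fallback sets out from diene 7 and comes back at dihydronaphthoquinone 11. Commercial 5-bromovanillin is converted by Dakin oxidation (H2O2, NaOH) into 2-bromo-6-methoxybenzene-1,4-diol F1. F1 is oxidised (FeCl3 or CAN) to 2-bromo-6-methoxycyclohexa-2,5-diene-1,4-dione F2. F2 reacts with 7 at its bromo-substituted double bond (PhMe, 50 °C); bromine and the C1 carbonyl both send the CH2 terminus of the diene to the unsubstituted carbon, giving the 8a-bromo cycloadduct F3. Et3N then removes HBr from F3 to give 11, which tautomerises to 12 and needs only one oxidation equivalent (air or 8) to reach 13.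

Step 2. The risks are low conversion with the 1,1-disubstituted boronate, stilbene homodimer from 4, and an impure alkene geometry. The fallback sets out from vinyl bromide 3, bypasses 6 and comes back at diene 7. Commercial 1-(4-hydroxy-3-methoxyphenyl)propan-2-one is condensed with tosylhydrazide (MeOH, 60 °C) to N'-[1-(4-hydroxy-3-methoxyphenyl)propan-2-ylidene]-4-methylbenzenesulfonohydrazide F4. F4 is coupled with 3 under Barluenga conditions (Pd2(dba)3, XPhos, LiOtBu, dioxane, 90 °C). The palladium carbene inserts into the alkenyl–Pd bond and β-hydride elimination toward the benzylic hydrogen gives 7; the (E)-isomer is separated if a mixture forms.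

Step 1. The risks are O-allylation of the free phenol, protodeboronation of 2, and a second arylation at the vinyl bromide. The fallback sets out from dibromide 1 and comes back at 3. Commercial 4-bromo-2-methoxyphenol is silylated (TBSCl, imidazole) to (4-bromo-2-methoxyphenoxy)(tert-butyl)dimethylsilane F5. F5 is converted with Mg in THF into [4-(tert-butyldimethylsilyloxy)-3-methoxyphenyl]magnesium bromide F6. F6 is coupled with 1 at the allylic position (CuI cat., THF, 0 °C) to give [4-(2-bromoprop-2-en-1-yl)-2-methoxyphenoxy](tert-butyl)dimethylsilane F7. TBAF/AcOH then gives 3.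

**Further compounds**
F1 | step 4 | 2-bromo-6-methoxybenzene-1,4-diol | COc1cc(O)cc(Br)c1O
F2 | step 4 | 2-bromo-6-methoxycyclohexa-2,5-diene-1,4-dione | COC1=CC(=O)C=C(Br)C1=O
F3 | step 4 | racemic 8a-bromo cycloadduct, H-4a, H-8 and Br-8a all cis (one enantiomer drawn): 8a-bromo-6-(4-hydroxy-3-methoxybenzyl)-8-(4-hydroxy-3-methoxyphenyl)-2-methoxy-7-methyl-4a,5,8,8a-tetrahydronaphthalene-1,4-dione | COC1=CC(=O)[C@@H]2CC(Cc3ccc(O)c(OC)c3)=C(C)[C@H](c3ccc(O)c(OC)c3)[C@]2(Br)C1=O
F4 | step 2 | N'-[(2E)-1-(4-hydroxy-3-methoxyphenyl)propan-2-ylidene]-4-methylbenzenesulfonohydrazide | COc1cc(C/C(C)=N/NS(=O)(=O)c2ccc(C)cc2)ccc1O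
F5 | step 1 | (4-bromo-2-methoxyphenoxy)(tert-butyl)dimethylsilane | COc1cc(Br)ccc1O[Si](C)(C)C(C)(C)C
F6 | step 1 | [4-(tert-butyldimethylsilyloxy)-3-methoxyphenyl]magnesium bromide | COc1cc([Mg]Br)ccc1O[Si](C)(C)C(C)(C)C
F7 | step 1 | [4-(2-bromoprop-2-en-1-yl)-2-methoxyphenoxy](tert-butyl)dimethylsilane | COc1cc(CC(Br)=C)ccc1O[Si](C)(C)C(C)(C)C
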